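## Structural features

The target is a linear octamer of the phlorotannin type: eight benzene rings (A to H, lettered from the 2,4,6-trihydroxyphenyl end) joined only by seven diaryl ether oxygens, with 21 free phenolic hydroxyls and no carbon–carbon bond between rings. It has no stereocentre, so no stereocentres stand next to each other and the whole problem is one of regiochemistry. Ring A is a phloroglucinol whose C1 carries the ether to C1 of ring B; ring B has hydroxyls at C3 and C4 and its second ether at C5. Rings C, E and G carry ethers on the adjacent carbons C1 and C6 and hydroxyls at C3, C4 and C5; rings D and F are 3,5-dihydroxylated 1,4-diethers; ring H is a 3,4,5-trihydroxyphenyl group. The free polyphenol (pyrogallol-like arrays on rings C, E, G and H, a catechol on ring B) is readily oxidised, above all in base, so the hydroxyls have to travel as methyl ethers until the last step. The real difficulty is that six of the seven ether oxygens sit on a carbon with two oxygenated neighbours (C1 of ring A, C6 of rings C, E and G, C4 of rings D and F), where metal-mediated C–O coupling is unreliable, and that many near-equivalent oxygens must be told apart. The key step exploits ring A: its carbons C1 to C6 map onto C4, C3, C2, C7, C6 and C5 of a 3,5-dioxoheptanedioate, its three hydroxyls are the two ketone oxygens and one ester carbonyl oxygen, and the ether oxygen already sits on the central sp3 carbon, so the most hindered ether exists as an ordinary alkyl aryl ether before the ring does. For rings C to H, the carbon attacked in each ether-forming event has an ortho or para neighbour that is oxygenated in the target, so a formyl group there can activate fluoride displacement and then become that oxygen.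

## Logic of the disconnections

39 is cut at its twenty O–CH3 bonds to give 38. The free polyphenol cannot be carried through basic or oxidising steps, whereas the methyl ethers are stable and chromatographable; the one free hydroxyl of 38 (ring H, C4) is harmless. The forward step must cleave every alkyl–oxygen bond and leave the seven aryl–oxygen–aryl bonds intact.

38 is cut six times at the O–C1 bond of the ring nearer to H, and each oxygen needed for the next bond is traced back to a formyl group: 38 from 36, 36 from 35 and 23, 35 from 33, 33 from 32 and 19, 32 from 30, 30 from 29 and 23, 29 from 27, 27 from 26 and 19, 26 from 24, 24 from 22 and 23, 22 from 20, and 20 from 16 and 19. One fluoroaldehyde cannot serve all six rings. Rings D, F and H need the formyl group para to fluorine (23), because their C4 oxygen is para to the carbon attacked. Rings C, E and G need it ortho (19), because their next oxygen is at C6 and their C3 to C5 oxygens can be present from the start. The hexamer C to H thus reduces to two monomers, and every phenol is generated only when it is needed, so no protecting-group step is spent on rings C to H. The demand is fluoride displacement on methoxy-deactivated aldehydes by hindered phenoxides, and clean aryl migration in each peracid oxidation of an electron-rich oligomer.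

19 is cut at its C–CHO bond to 17. The two ring hydrogens of 17 are equivalent and each lies between fluorine and methoxy, so metalation can give only one isomer; the forward step must be run cold enough that the ortho-fluoro aryllithium does not lose fluoride.

16 is taken back through 15 and 14 to 12 by restoring the O–benzyl bond at ring B C5, removing the three ring A methyl groups and re-attaching a methoxycarbonyl group at ring A C3. The ester is the residue of the ring synthesis; it is removed at the trihydroxy stage, where the acid decarboxylates easily, and not after methylation, where a 2,6-dimethoxybenzoate would resist hydrolysis. Benzyl keeps the ring B C5 oxygen distinct from the three ring A oxygens that are methylated.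

12 is cut at the C3–C4 bond of ring A to the open chain 11. This replaces an aromatic ring carrying the most hindered ether of the molecule by a symmetrical acyclic tricarbonyl chain whose central carbon already bears the aryloxy group. The forward ring closure must go through carbon and not through an enol oxygen.

11 is cut at C4–C5 of the chain to 8 and 9, with 10 as the first-formed adduct. The nucleophile is the terminal carbon of a neutral bis(silyloxy)diene and not a lithium dianion, because 9 has an acidic methylene that a dianion would deprotonate. 8 comes from 6 through 7 by two O–Si bond formations.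

6 is cut at the aryl-O–CH2 bond to 4 and 5. The ether that will later be flanked by two hydroxyls is thereby made by SN2 displacement of a primary chloride next to a ketone, which has no steric problem.

4 is taken back to 2 by replacing the C1 oxygen of ring B with a formyl group (aryl migration to oxygen in the forward sense), and 2 to 1 by cutting the O–benzyl bond.

## Other disconnections considered

Alternative 1: The cut is made at the five C4–O(H) bonds of rings B, C, E, G and H, all traced back to formyl groups in pentaaldehyde A1. The forward step would be a fivefold Dakin-type oxidation (peracid or alkaline peroxide, then formate hydrolysis) to pentaphenol A2, which differs from the target only by sixteen methyl groups.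
- In favour: each formyl group would first act as the para-activator for a fluoride displacement, so activating group and latent hydroxyl are one; all oxidation falls into a single operation; A2 needs no re-protection.
- Against: the oxygens used for chain growth (C4 of rings D and F, C6 of rings C, E and G) must be free phenols during assembly. They cannot be made by the same oxidation while other equally electron-rich aldehydes are to be kept, so these rings would have to enter with protected oxygens, through couplings at doubly ortho-substituted positions. The building block for rings C, E and G (fluorine para to formyl with an oxygen next to the fluorine) is not a simple compound. Five aryl migrations on one substrate would all have to go to completion.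
- Comparison: mechanistically this is the reaction the chosen route uses six times, so the two plans are equal in precedent. Alternative 1 is the better on the number of oxidation operations, and because it buys ring A instead of building it, it would also shorten the front end (nine steps to 16 in the chosen plan). The chosen plan is stronger in that each oxidation creates exactly the phenoxide required for the next bond, and the ether at ring A C1 is not made by a coupling at all.

Alternative 2: Ring B is taken apart at C1–C6, C2–C3 and C3–C4 into cyclobutenone A3 (racemic, carrying rings C to H as a 3-aryloxy group) and the ethynyl ether A4 of ring A. Heating would open A3 to a vinylketene, which would add to A4 in a [2+2] sense; the new cyclobutenone would reopen to a dienylketene and close by 6π electrocyclisation to phenol A5.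
- In favour: the positions of all six substituents of ring B are fixed by the mechanism; the conditions are neutral; the ring A part and the hexamer part are united in the ring-forming event.
- Against: both partners are sensitive (aryl ethynyl ethers hydrate and polymerise; a 4-alkoxy-3-aryloxycyclobutenone is a labile vinylogous ester that must itself come from a ketene–alkyne cycloaddition). The cascade passes through two ketenes on a very large substrate. The ring C to H portion of A3 still requires the whole iterative ether chemistry, with its own differentiated start at ring C.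
- Comparison: on convergence Alternative 2 is the better plan, and in principle it is the equal of the chosen one, since both build an aromatic ring around ether oxygens that are already in place. It forms three ring bonds in one step against one in the Dieckmann closure, but the precursors are harder to reach and the step count would not fall.

Alternative 3: The C4–O bonds of rings D and F are cut by way of carbonyl insertion. The bis(diaryl ketone) A6 would be treated with a peracid under strong acid catalysis; the 2,6-dimethoxy-4-aryloxyphenyl groups would migrate from carbon to oxygen to give diester A7.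
- In favour: diaryl ketones are made by C–C chemistry that tolerates two ortho substituents far better than C–O coupling does, and the doubly ortho-methoxylated aryl group has a high migratory aptitude.
- Against: A7 is a bis-benzoate and contains two carbons more than the target skeleton. Each carbonyl would have to be extruded in a decarbonylative ether synthesis that is established only for much simpler esters; hydrolysis would merely return phenols and acids, with the ether bonds still unmade. The competing aryl groups (rings E and G) are also electron-rich, and strongly acidic peracid is a risk for eight methoxylated rings.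
- Comparison: on tolerance of steric crowding in the bond-forming event Alternative 3 is the better plan, and its aryl migration is the equal of the Baeyer–Villiger steps used in the chosen route. It is weaker on structure (wrong oxidation level and atom count at two junctions) and on step economy.

Key step: step 6

Assumption: 17 and 23 are treated as purchasable fluoroarenes; all other inputs are common catalogue chemicals.

## Steps

Step 1
Reactants: 1 3-hydroxy-4,5-dimethoxybenzaldehyde
Product: 2 3-(benzyloxy)-4,5-dimethoxybenzaldehyde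
Conditions: BnBr, K2CO3, DMF, 60 °C
Reagents that add atoms: benzyl bromide, BrCc1ccccc1
Why: Williamson etherification of the only phenol; the benzyl ether should survive peracid, base, silyl chloride and methoxide in steps 2 to 8 and is removed by hydrogenolysis in step 9.

Step 2
Reactants: 2 3-(benzyloxy)-4,5-dimethoxybenzaldehyde
Product: 4 3-(benzyloxy)-4,5-dimethoxyphenol, via aryl formate 3 (not isolated)
Conditions: mCPBA (1.1 equiv), CH2Cl2, 0 °C to rt; then Et3N, MeOH, rt
Reagents that add atoms: mCPBA (3-chloroperoxybenzoic acid), OOC(=O)c1cccc(Cl)c1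
Why: Baeyer–Villiger oxidation of an electron-rich benzaldehyde (Dakin-type): the trialkoxyaryl group migrates in the Criegee adduct, and the labile formate is methanolysed in the same pot.

Step 3
Reactants: 4 3-(benzyloxy)-4,5-dimethoxyphenol; 5 methyl 4-chloro-3-oxobutanoate
Product: 6 methyl 4-[3-(benzyloxy)-4,5-dimethoxyphenoxy]-3-oxobutanoate
Conditions: NaH (2.1 equiv), THF, 0 °C to rt; then 1 M HCl
Reagents that add atoms: none
Why: Williamson-type SN2 displacement of the primary chloride next to the ketone by the phenoxide; the second equivalent of NaH holds the β-keto ester as its enolate and so suppresses self-condensation.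

Step 4
Reactants: 6 methyl 4-[3-(benzyloxy)-4,5-dimethoxyphenoxy]-3-oxobutanoate
Product: 8 1-methoxy-1,3-bis(trimethylsilyloxy)-4-[3-(benzyloxy)-4,5-dimethoxyphenoxy]buta-1,3-diene, via mono(silyl enol ether) 7 (not isolated)
Conditions: Me3SiCl, Et3N, toluene, rt; filter under Ar, concentrate; then LiN(iPr)2, THF, −78 °C; Me3SiCl, −78 °C to rt
Reagents that add atoms: chlorotrimethylsilane, C[Si](C)(C)Cl
Why: Stepwise silyl enol ether formation (soft enolisation, then γ-deprotonation of the silyloxy crotonate and O-silylation) should give the 1,3-bis(silyloxy)diene, a neutral equivalent of the acetoacetate dianion; the double-bond geometry is of no consequence.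

Step 5
Reactants: 8 1-methoxy-1,3-bis(trimethylsilyloxy)-4-[3-(benzyloxy)-4,5-dimethoxyphenoxy]buta-1,3-diene; 9 methyl 3-chloro-3-oxopropanoate (methyl malonyl chloride)
Product: 11 dimethyl 4-[3-(benzyloxy)-4,5-dimethoxyphenoxy]-3,5-dioxoheptanedioate, via silyl ketene acetal 10 (not isolated)
Conditions: CH2Cl2, −78 °C to rt; then 1 M HCl
Reagents that add atoms: none
Why: Acylation of a 1,3-bis(silyloxy)diene by an acid chloride at its terminal carbon (vinylogous Mukaiyama-type Claisen condensation); with no amine or metal enolate present the acidic methylene of 9 is not deprotonated, and the acidic work-up removes the remaining silyl group.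

Step 6
Reactants: 11 dimethyl 4-[3-(benzyloxy)-4,5-dimethoxyphenoxy]-3,5-dioxoheptanedioate
Product: 12 methyl 3-[3-(benzyloxy)-4,5-dimethoxyphenoxy]-2,4,6-trihydroxybenzoate
Conditions: Mg(OMe)2 (3 equiv), MeOH, reflux, Ar; then 1 M HCl, 0 °C
Reagents that add atoms: none
Why: Mg(OMe)2 removes first the C4 proton between the two ketones and then a C2 proton, and the magnesium chelate of the 3,5-dicarbonyl unit holds the chain folded so that C2 lies over the C7 ester carbonyl. The C2 carbanion adds to that carbonyl, methoxide leaves, and the resulting 2,4,6-trioxocyclohexanecarboxylate enolises at once to the aromatic trihydroxybenzoate; this is an intramolecular Claisen (Dieckmann) condensation. The closest known reaction type is the base-mediated cyclisation of 3,5-dioxoheptanedioates and related tri-β-carbonyl esters to phloroglucinol derivatives, the laboratory counterpart of polyketide folding; only the 4-aryloxy substituent is new. Ring A closes in a 6-exo-trig mode at the ester carbonyl, with the double bond of the attacking ester enolate (C1=C2) outside the new ring, which is a favoured closure. No stereocentre is created, and C4 ends as the sp2 carbon C1 of ring A. The selectivity required is attack through carbon and not through a ketone enol oxygen, which would give a 4-hydroxy-2-pyranone. Three features should secure it: the chain is symmetrical about C4, so both ends lead to the same benzoate; Mg(OMe)2 in methanol can reopen pyranones to the chain, whereas the deprotonated aromatic product cannot revert; and the fully enolised 2-aryloxy-1,3-diketone is protected against retro-Claisen cleavage.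

Step 7
Reactants: 12 methyl 3-[3-(benzyloxy)-4,5-dimethoxyphenoxy]-2,4,6-trihydroxybenzoate
Product: 14 2-[3-(benzyloxy)-4,5-dimethoxyphenoxy]benzene-1,3,5-triol, via carboxylic acid 13 (not isolated)
Conditions: 2 M NaOH (aq, degassed), 90 °C, Ar; then HCl to pH 2, 60 °C
Reagents that add atoms: none
Why: Saponification gives the 2,4,6-trihydroxybenzoic acid, which should lose CO2 readily through its keto tautomer (a β-keto acid); air is excluded because the phloroglucinolate is oxidisable.

Step 8
Reactants: 14 2-[3-(benzyloxy)-4,5-dimethoxyphenoxy]benzene-1,3,5-triol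
Product: 15 1-(benzyloxy)-2,3-dimethoxy-5-(2,4,6-trimethoxyphenoxy)benzene
Conditions: Me2SO4, K2CO3, acetone, reflux, Ar
Reagents that add atoms: dimethyl sulfate, COS(=O)(=O)OC
Why: Williamson O-methylation of the three phenols; the hard electrophile with carbonate in acetone is the combination under which phloroglucinols are methylated on oxygen and not on carbon, and the benzyl ether is untouched.

Step 9
Reactants: 15 1-(benzyloxy)-2,3-dimethoxy-5-(2,4,6-trimethoxyphenoxy)benzene
Product: 16 2,3-dimethoxy-5-(2,4,6-trimethoxyphenoxy)phenol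
Conditions: H2 (1 atm), 10% Pd/C, EtOAc–MeOH, rt
Reagents that add atoms: none
Why: Hydrogenolysis of the benzyl ether frees only the C5 oxygen of ring B; methyl and diaryl ethers are inert.

Step 10
Reactants: 17 5-fluoro-1,2,3-trimethoxybenzene
Product: 19 6-fluoro-2,3,4-trimethoxybenzaldehyde, via aryllithium 18 (not isolated)
Conditions: n-BuLi, THF, −78 °C; DMF, −78 to 0 °C; then 1 M HCl
Reagents that add atoms: N,N-dimethylformamide, CN(C)C=O
Why: Directed ortho-metalation followed by formylation; the two ring hydrogens are equivalent and each is flanked by fluorine and methoxy, so a single aryllithium should form, and at −78 °C it does not lose LiF to an aryne.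

Step 11
Reactants: 16 2,3-dimethoxy-5-(2,4,6-trimethoxyphenoxy)phenol; 19 6-fluoro-2,3,4-trimethoxybenzaldehyde
Product: 20 trimer aldehyde A–C
Conditions: Cs2CO3, DMSO, 100 °C, Ar
Reagents that add atoms: none
Why: SNAr by addition–elimination: the phenoxide displaces the fluoride ortho to the formyl group through a Meisenheimer adduct stabilised by that group; the methoxy groups are far poorer leaving groups and should stay.

Step 12
Reactants: 20 trimer aldehyde A–C
Product: 22 trimer phenol A–C, via trimer formate 21 (not isolated)
Conditions: mCPBA (1.1 equiv), CH2Cl2, 0 °C; then Et3N, MeOH, rt, Ar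
Reagents that add atoms: mCPBA (3-chloroperoxybenzoic acid), OOC(=O)c1cccc(Cl)c1
Why: Baeyer–Villiger oxidation with aryl migration (Dakin-type); the ring carrying two ortho oxygens migrates readily, and methanolysis of the formate frees the C6 hydroxyl of ring C; the peracid is kept near one equivalent to spare the methoxylated rings.

Step 13
Reactants: 22 trimer phenol A–C; 23 4-fluoro-2,6-dimethoxybenzaldehyde
Product: 24 tetramer aldehyde A–D
Conditions: Cs2CO3, DMSO, 100 °C, Ar
Reagents that add atoms: none
Why: SNAr of the fluoride para to the formyl group; both methoxy groups are meta to the carbon attacked and do not destabilise the Meisenheimer adduct.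

Step 14
Reactants: 24 tetramer aldehyde A–D
Product: 26 tetramer phenol A–D, via tetramer formate 25 (not isolated)
Conditions: mCPBA (1.1 equiv), CH2Cl2, 0 °C; then Et3N, MeOH, rt, Ar
Reagents that add atoms: mCPBA (3-chloroperoxybenzoic acid), OOC(=O)c1cccc(Cl)c1
Why: Baeyer–Villiger oxidation of a 2,6-dimethoxybenzaldehyde, a substrate class in which aryl migration dominates, then formate methanolysis to the C4 hydroxyl of ring D.

Step 15
Reactants: 26 tetramer phenol A–D; 19 6-fluoro-2,3,4-trimethoxybenzaldehyde
Product: 27 pentamer aldehyde A–E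
Conditions: Cs2CO3, DMSO, 110 °C, Ar
Reagents that add atoms: none
Why: SNAr as in step 11; the 2,6-dimethoxyphenoxide is hindered but electron-rich, and the electrophilic carbon has only hydrogen and formyl as neighbours.

Step 16
Reactants: 27 pentamer aldehyde A–E
Product: 29 pentamer phenol A–E, via pentamer formate 28 (not isolated)
Conditions: mCPBA (1.1 equiv), CH2Cl2, 0 °C; then Et3N, MeOH, rt, Ar
Reagents that add atoms: mCPBA (3-chloroperoxybenzoic acid), OOC(=O)c1cccc(Cl)c1
Why: Baeyer–Villiger oxidation and formate methanolysis as in step 12, giving the C6 hydroxyl of ring E.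

Step 17
Reactants: 29 pentamer phenol A–E; 23 4-fluoro-2,6-dimethoxybenzaldehyde
Product: 30 hexamer aldehyde A–F
Conditions: Cs2CO3, DMSO, 100 °C, Ar
Reagents that add atoms: none
Why: SNAr of the para-fluoride as in step 13.

Step 18
Reactants: 30 hexamer aldehyde A–F
Product: 32 hexamer phenol A–F, via hexamer formate 31 (not isolated)
Conditions: mCPBA (1.1 equiv), CH2Cl2, 0 °C; then Et3N, MeOH, rt, Ar
Reagents that add atoms: mCPBA (3-chloroperoxybenzoic acid), OOC(=O)c1cccc(Cl)c1
Why: Baeyer–Villiger oxidation and formate methanolysis as in step 14, giving the C4 hydroxyl of ring F.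

Step 19
Reactants: 32 hexamer phenol A–F; 19 6-fluoro-2,3,4-trimethoxybenzaldehyde
Product: 33 heptamer aldehyde A–G
Conditions: Cs2CO3, DMSO, 110 °C, Ar
Reagents that add atoms: none
Why: SNAr of the ortho-fluoride as in step 15.

Step 20
Reactants: 33 heptamer aldehyde A–G
Product: 35 heptamer phenol A–G, via heptamer formate 34 (not isolated)
Conditions: mCPBA (1.1 equiv), CH2Cl2, 0 °C; then Et3N, MeOH, rt, Ar
Reagents that add atoms: mCPBA (3-chloroperoxybenzoic acid), OOC(=O)c1cccc(Cl)c1
Why: Baeyer–Villiger oxidation and formate methanolysis as in step 12, giving the C6 hydroxyl of ring G.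

Step 21
Reactants: 35 heptamer phenol A–G; 23 4-fluoro-2,6-dimethoxybenzaldehyde
Product: 36 octamer aldehyde A–H
Conditions: Cs2CO3, DMSO, 100 °C, Ar
Reagents that add atoms: none
Why: SNAr of the para-fluoride as in step 13; it completes the chain of eight rings.

Step 22
Reactants: 36 octamer aldehyde A–H
Product: 38 octamer phenol A–H, via octamer formate 37 (not isolated)
Conditions: mCPBA (1.1 equiv), CH2Cl2, 0 °C; then Et3N, MeOH, rt, Ar
Reagents that add atoms: mCPBA (3-chloroperoxybenzoic acid), OOC(=O)c1cccc(Cl)c1
Why: Baeyer–Villiger oxidation and formate methanolysis as in step 14; the C4 oxygen of ring H is thereby in place and needs no protection before the last step.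

Step 23
Reactants: 38 octamer phenol A–H
Product: 39 CNP0175816.0 (target)
Conditions: BBr3 (excess), CH2Cl2, −78 °C to rt; MeOH, −78 °C; reversed-phase chromatography under Ar
Reagents that add atoms: none
Why: Lewis acid-mediated cleavage of aryl methyl ethers: BBr3 binds each methoxy oxygen and bromide removes the methyl group by SN2, whereas the diaryl ether oxygens have no sp3 carbon to be attacked; methanol releases the 21 phenols from their borate esters.

## Compound list

1 | 3-hydroxy-4,5-dimethoxybenzaldehyde | COc1cc(C=O)cc(O)c1OC | starting material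
2 | 3-(benzyloxy)-4,5-dimethoxybenzaldehyde | COc1cc(C=O)cc(OCc2ccccc2)c1OC | intermediate
3 | 3-(benzyloxy)-4,5-dimethoxyphenyl formate (not isolated) | COc1cc(OC=O)cc(OCc2ccccc2)c1OC | intermediate
4 | 3-(benzyloxy)-4,5-dimethoxyphenol | COc1cc(O)cc(OCc2ccccc2)c1OC | intermediate
5 | methyl 4-chloro-3-oxobutanoate (methyl 4-chloroacetoacetate) | COC(=O)CC(=O)CCl | starting material
6 | methyl 4-[3-(benzyloxy)-4,5-dimethoxyphenoxy]-3-oxobutanoate | COC(=O)CC(=O)COc1cc(OC)c(OC)c(OCc2ccccc2)c1 | intermediate
7 | methyl 4-[3-(benzyloxy)-4,5-dimethoxyphenoxy]-3-(trimethylsilyloxy)but-2-enoate (not isolated; double-bond geometry not defined) | COC(=O)C=C(O[Si](C)(C)C)COc1cc(OC)c(OC)c(OCc2ccccc2)c1 | intermediate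
8 | 1-methoxy-1,3-bis(trimethylsilyloxy)-4-[3-(benzyloxy)-4,5-dimethoxyphenoxy]buta-1,3-diene (double-bond geometry not defined) | COC(O[Si](C)(C)C)=CC(O[Si](C)(C)C)=COc1cc(OC)c(OC)c(OCc2ccccc2)c1 | intermediate
9 | methyl 3-chloro-3-oxopropanoate (methyl malonyl chloride) | COC(=O)CC(=O)Cl | starting material
10 | silyl ketene acetal of 11: methyl 4-[3-(benzyloxy)-4,5-dimethoxyphenoxy]-7-methoxy-3,5-dioxo-7-(trimethylsilyloxy)hept-6-enoate (not isolated; racemic, geometry not defined) | COC(O[Si](C)(C)C)=CC(=O)C(Oc1cc(OC)c(OC)c(OCc2ccccc2)c1)C(=O)CC(=O)OC | intermediate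
11 | dimethyl 4-[3-(benzyloxy)-4,5-dimethoxyphenoxy]-3,5-dioxoheptanedioate | COC(=O)CC(=O)C(Oc1cc(OC)c(OC)c(OCc2ccccc2)c1)C(=O)CC(=O)OC | intermediate
12 | methyl 3-[3-(benzyloxy)-4,5-dimethoxyphenoxy]-2,4,6-trihydroxybenzoate | COC(=O)c1c(O)cc(O)c(Oc2cc(OC)c(OC)c(OCc3ccccc3)c2)c1O | intermediate
13 | 3-[3-(benzyloxy)-4,5-dimethoxyphenoxy]-2,4,6-trihydroxybenzoic acid (not isolated) | OC(=O)c1c(O)cc(O)c(Oc2cc(OC)c(OC)c(OCc3ccccc3)c2)c1O | intermediate
14 | 2-[3-(benzyloxy)-4,5-dimethoxyphenoxy]benzene-1,3,5-triol | Oc1cc(O)c(Oc2cc(OC)c(OC)c(OCc3ccccc3)c2)c(O)c1 | intermediate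
15 | 1-(benzyloxy)-2,3-dimethoxy-5-(2,4,6-trimethoxyphenoxy)benzene | COc1cc(OC)c(Oc2cc(OC)c(OC)c(OCc3ccccc3)c2)c(OC)c1 | intermediate
16 | 2,3-dimethoxy-5-(2,4,6-trimethoxyphenoxy)phenol (dimer phenol A–B) | COc1cc(OC)c(Oc2cc(OC)c(OC)c(O)c2)c(OC)c1 | intermediate
17 | 5-fluoro-1,2,3-trimethoxybenzene | COc1cc(F)cc(OC)c1OC | starting material
18 | (6-fluoro-2,3,4-trimethoxyphenyl)lithium (not isolated) | [Li]c1c(F)cc(OC)c(OC)c1OC | intermediate
19 | 6-fluoro-2,3,4-trimethoxybenzaldehyde | COc1cc(F)c(C=O)c(OC)c1OC | intermediate
20 | trimer aldehyde A–C: 6-[2,3-dimethoxy-5-(2,4,6-trimethoxyphenoxy)phenoxy]-2,3,4-trimethoxybenzaldehyde | COc1cc(OC)c(Oc2cc(OC)c(OC)c(Oc3cc(OC)c(OC)c(OC)c3C=O)c2)c(OC)c1 | intermediate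
21 | trimer formate A–C: formate ester of 22 (not isolated) | COc1cc(OC)c(Oc2cc(OC)c(OC)c(Oc3cc(OC)c(OC)c(OC)c3OC=O)c2)c(OC)c1 | intermediate
22 | trimer phenol A–C: 6-[2,3-dimethoxy-5-(2,4,6-trimethoxyphenoxy)phenoxy]-2,3,4-trimethoxyphenol | COc1cc(OC)c(Oc2cc(OC)c(OC)c(Oc3cc(OC)c(OC)c(OC)c3O)c2)c(OC)c1 | intermediate
23 | 4-fluoro-2,6-dimethoxybenzaldehyde | COc1cc(F)cc(OC)c1C=O | starting material
24 | tetramer aldehyde A–D: 22 with its phenolic oxygen bonded to a 4-formyl-3,5-dimethoxyphenyl group (ring D) | COc1cc(OC)c(Oc2cc(OC)c(OC)c(Oc3cc(OC)c(OC)c(OC)c3Oc3cc(OC)c(C=O)c(OC)c3)c2)c(OC)c1 | intermediate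
25 | tetramer formate A–D: formate ester of 26 (not isolated) | COc1cc(OC)c(Oc2cc(OC)c(OC)c(Oc3cc(OC)c(OC)c(OC)c3Oc3cc(OC)c(OC=O)c(OC)c3)c2)c(OC)c1 | intermediate
26 | tetramer phenol A–D: as 24 with hydroxyl in place of formyl (ring D is 4-hydroxy-3,5-dimethoxyphenyl) | COc1cc(OC)c(Oc2cc(OC)c(OC)c(Oc3cc(OC)c(OC)c(OC)c3Oc3cc(OC)c(O)c(OC)c3)c2)c(OC)c1 | intermediate
27 | pentamer aldehyde A–E: 26 with its phenolic oxygen bonded to a 2-formyl-3,4,5-trimethoxyphenyl group (ring E) | COc1cc(OC)c(Oc2cc(OC)c(OC)c(Oc3cc(OC)c(OC)c(OC)c3Oc3cc(OC)c(Oc4cc(OC)c(OC)c(OC)c4C=O)c(OC)c3)c2)c(OC)c1 | intermediate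
28 | pentamer formate A–E: formate ester of 29 (not isolated) | COc1cc(OC)c(Oc2cc(OC)c(OC)c(Oc3cc(OC)c(OC)c(OC)c3Oc3cc(OC)c(Oc4cc(OC)c(OC)c(OC)c4OC=O)c(OC)c3)c2)c(OC)c1 | intermediate
29 | pentamer phenol A–E: as 27 with hydroxyl in place of formyl (ring E is 2-hydroxy-3,4,5-trimethoxyphenyl) | COc1cc(OC)c(Oc2cc(OC)c(OC)c(Oc3cc(OC)c(OC)c(OC)c3Oc3cc(OC)c(Oc4cc(OC)c(OC)c(OC)c4O)c(OC)c3)c2)c(OC)c1 | intermediate
30 | hexamer aldehyde A–F: 29 with its phenolic oxygen bonded to a 4-formyl-3,5-dimethoxyphenyl group (ring F) | COc1cc(OC)c(Oc2cc(OC)c(OC)c(Oc3cc(OC)c(OC)c(OC)c3Oc3cc(OC)c(Oc4cc(OC)c(OC)c(OC)c4Oc4cc(OC)c(C=O)c(OC)c4)c(OC)c3)c2)c(OC)c1 | intermediate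
31 | hexamer formate A–F: formate ester of 32 (not isolated) | COc1cc(OC)c(Oc2cc(OC)c(OC)c(Oc3cc(OC)c(OC)c(OC)c3Oc3cc(OC)c(Oc4cc(OC)c(OC)c(OC)c4Oc4cc(OC)c(OC=O)c(OC)c4)c(OC)c3)c2)c(OC)c1 | intermediate
32 | hexamer phenol A–F: as 30 with hydroxyl in place of formyl | COc1cc(OC)c(Oc2cc(OC)c(OC)c(Oc3cc(OC)c(OC)c(OC)c3Oc3cc(OC)c(Oc4cc(OC)c(OC)c(OC)c4Oc4cc(OC)c(O)c(OC)c4)c(OC)c3)c2)c(OC)c1 | intermediate
33 | heptamer aldehyde A–G: 32 with its phenolic oxygen bonded to a 2-formyl-3,4,5-trimethoxyphenyl group (ring G) | COc1cc(OC)c(Oc2cc(OC)c(OC)c(Oc3cc(OC)c(OC)c(OC)c3Oc3cc(OC)c(Oc4cc(OC)c(OC)c(OC)c4Oc4cc(OC)c(Oc5cc(OC)c(OC)c(OC)c5C=O)c(OC)c4)c(OC)c3)c2)c(OC)c1 | intermediate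
34 | heptamer formate A–G: formate ester of 35 (not isolated) | COc1cc(OC)c(Oc2cc(OC)c(OC)c(Oc3cc(OC)c(OC)c(OC)c3Oc3cc(OC)c(Oc4cc(OC)c(OC)c(OC)c4Oc4cc(OC)c(Oc5cc(OC)c(OC)c(OC)c5OC=O)c(OC)c4)c(OC)c3)c2)c(OC)c1 | intermediate
35 | heptamer phenol A–G: as 33 with hydroxyl in place of formyl | COc1cc(OC)c(Oc2cc(OC)c(OC)c(Oc3cc(OC)c(OC)c(OC)c3Oc3cc(OC)c(Oc4cc(OC)c(OC)c(OC)c4Oc4cc(OC)c(Oc5cc(OC)c(OC)c(OC)c5O)c(OC)c4)c(OC)c3)c2)c(OC)c1 | intermediate
36 | octamer aldehyde A–H: 35 with its phenolic oxygen bonded to a 4-formyl-3,5-dimethoxyphenyl group (ring H) | COc1cc(OC)c(Oc2cc(OC)c(OC)c(Oc3cc(OC)c(OC)c(OC)c3Oc3cc(OC)c(Oc4cc(OC)c(OC)c(OC)c4Oc4cc(OC)c(Oc5cc(OC)c(OC)c(OC)c5Oc5cc(OC)c(C=O)c(OC)c5)c(OC)c4)c(OC)c3)c2)c(OC)c1 | intermediate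
37 | octamer formate A–H: formate ester of 38 (not isolated) | COc1cc(OC)c(Oc2cc(OC)c(OC)c(Oc3cc(OC)c(OC)c(OC)c3Oc3cc(OC)c(Oc4cc(OC)c(OC)c(OC)c4Oc4cc(OC)c(Oc5cc(OC)c(OC)c(OC)c5Oc5cc(OC)c(OC=O)c(OC)c5)c(OC)c4)c(OC)c3)c2)c(OC)c1 | intermediate
38 | octamer phenol A–H: eicosamethyl ether of the target with the C4 hydroxyl of ring H free | COc1cc(OC)c(Oc2cc(OC)c(OC)c(Oc3cc(OC)c(OC)c(OC)c3Oc3cc(OC)c(Oc4cc(OC)c(OC)c(OC)c4Oc4cc(OC)c(Oc5cc(OC)c(OC)c(OC)c5Oc5cc(OC)c(O)c(OC)c5)c(OC)c4)c(OC)c3)c2)c(OC)c1 | intermediate
39 | CNP0175816.0 (octamer with 21 free hydroxyls, no stereocentre) | Oc1cc(O)c(Oc2cc(O)c(O)c(Oc3cc(O)c(O)c(O)c3Oc3cc(O)c(Oc4cc(O)c(O)c(O)c4Oc4cc(O)c(Oc5cc(O)c(O)c(O)c5Oc5cc(O)c(O)c(O)c5)c(O)c4)c(O)c3)c2)c(O)c1 | target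

## Step count and least certain steps

Total: 23 steps. Longest linear sequence: 22 steps (steps 1 to 9 and 11 to 23); step 10 is a one-step side branch.

**Step 6 (key step).** Most likely failure: closure through oxygen (lactonisation of a ketone enol onto an ester, giving a 4-hydroxy-2-pyranone), or loss of one malonyl arm by retro-Claisen attack of methoxide on a ketone. The aryloxy group crowds the central carbon and makes the flanking ketones more electrophilic. Sodium methoxide would be tried as a stronger base before the approach is changed.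
Fallback: ring A is bought and the A–B ether is made by fluoride displacement. It sets out from 23. BCl3 (CH2Cl2, −78 to 0 °C) should remove one methyl group ortho to the formyl group through the boron chelate, giving 4-fluoro-2-hydroxy-6-methoxybenzaldehyde F1. Benzylation (BnBr, K2CO3, DMF) gives 2-(benzyloxy)-4-fluoro-6-methoxybenzaldehyde F2. Displacement of its para-fluoride by bought 2,4,6-trimethoxyphenol F3 (Cs2CO3, DMSO, 100 °C) gives 2-(benzyloxy)-6-methoxy-4-(2,4,6-trimethoxyphenoxy)benzaldehyde F4. Peracid oxidation gives 2-(benzyloxy)-6-methoxy-4-(2,4,6-trimethoxyphenoxy)phenyl formate F5, and methanolysis gives 2-(benzyloxy)-6-methoxy-4-(2,4,6-trimethoxyphenoxy)phenol F6. Methylation (Me2SO4, K2CO3, acetone) returns to the route at 15.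

**Step 5.** Most likely failure: acylation at oxygen or at C2 of the diene instead of C4, or protodesilylation back to 6 by traces of HCl from the acid chloride. C4 carries the aryloxy group and is more hindered than in the parent diene.
Fallback: the chain is made first and the aryl ether last, by carbenoid O–H insertion. It sets out from 9 and 4. Bought 1-methoxy-1,3-bis(trimethylsilyloxy)buta-1,3-diene F7 is acylated by 9 under the conditions of step 5 to give dimethyl 3,5-dioxoheptanedioate F8. Diazo transfer (4-acetamidobenzenesulfonyl azide, Et3N, MeCN, 0 °C) at the most acidic, central methylene gives dimethyl 4-diazo-3,5-dioxoheptanedioate F9. Rh2(OAc)4 (1 mol%) in toluene at 80 °C in the presence of 4 should insert the carbenoid into the phenolic O–H bond and return to the route at 11.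

**Step 15 (the same concern applies to steps 11 and 19).** Most likely failure: sluggish fluoride displacement. The fluorine of 19 is para to a methoxy group on a ring with three donors, and the phenoxide of 26 is doubly ortho-substituted; prolonged heating invites oxidative decay of the phenoxide and demethylation of activated methoxy groups.
Fallback: copper-catalysed Ullmann ether synthesis with the bromo analogue. It sets out from 26. Bought 5-bromo-1,2,3-trimethoxybenzene F10 is formylated at its only kind of free position (Cl2CHOMe, TiCl4, CH2Cl2, 0 °C, Rieche formylation) to give 6-bromo-2,3,4-trimethoxybenzaldehyde F11. Coupling of 26 with F11 (CuI, picolinic acid, K3PO4, DMSO, 90 °C) returns to the route at 27.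

**Step 14 (the same concern applies to steps 12, 16, 18, 20 and 22).** Most likely failure: over-oxidation of the methoxylated rings or of the newly formed electron-rich phenol by the peracid, or hydride migration in place of aryl migration leading to a carboxylic acid.
Fallback: ring D enters with its oxygen already in place, so no oxidation is needed. It sets out from 22. Bought 4-bromo-2,6-dimethoxyphenol F12 is benzylated (BnBr, K2CO3) to give 2-(benzyloxy)-5-bromo-1,3-dimethoxybenzene F13. Ullmann coupling with 22 (CuI, picolinic acid, K3PO4, DMSO, 100 °C) gives tetramer benzyl ether F14. Hydrogenolysis (H2, Pd/C) returns to the route at 26.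

**Step 23.** Most likely failure: incomplete cleavage of the twenty methyl ethers as boron chelates precipitate, and oxidative loss of the polyphenol during isolation.
Fallback: the product is captured as its peracetate. It sets out from 38. The crude material from the BBr3 treatment is acetylated (Ac2O, pyridine) to give target henicosaacetate F15, which is purified on silica; partially methylated acetates are separated and returned to demethylation. Acid methanolysis (HCl in MeOH, rt, Ar) returns to the route at 39.

## Further compounds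

F1 | step 6 | 4-fluoro-2-hydroxy-6-methoxybenzaldehyde | COc1cc(F)cc(O)c1C=O
F2 | step 6 | 2-(benzyloxy)-4-fluoro-6-methoxybenzaldehyde | COc1cc(F)cc(OCc2ccccc2)c1C=O
F3 | step 6 | 2,4,6-trimethoxyphenol (bought) | COc1cc(OC)c(O)c(OC)c1
F4 | step 6 | 2-(benzyloxy)-6-methoxy-4-(2,4,6-trimethoxyphenoxy)benzaldehyde | COc1cc(OC)c(Oc2cc(OC)c(C=O)c(OCc3ccccc3)c2)c(OC)c1
F5 | step 6 | 2-(benzyloxy)-6-methoxy-4-(2,4,6-trimethoxyphenoxy)phenyl formate | COc1cc(OC)c(Oc2cc(OC)c(OC=O)c(OCc3ccccc3)c2)c(OC)c1
F6 | step 6 | 2-(benzyloxy)-6-methoxy-4-(2,4,6-trimethoxyphenoxy)phenol | COc1cc(OC)c(Oc2cc(OC)c(O)c(OCc3ccccc3)c2)c(OC)c1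
F7 | step 5 | 1-methoxy-1,3-bis(trimethylsilyloxy)buta-1,3-diene (bought) | COC(O[Si](C)(C)C)=CC(=C)O[Si](C)(C)C
F8 | step 5 | dimethyl 3,5-dioxoheptanedioate | COC(=O)CC(=O)CC(=O)CC(=O)OC
F9 | step 5 | dimethyl 4-diazo-3,5-dioxoheptanedioate | COC(=O)CC(=O)C(=[N+]=[N-])C(=O)CC(=O)OC
F10 | step 15 | 5-bromo-1,2,3-trimethoxybenzene (bought) | COc1cc(Br)cc(OC)c1OC
F11 | step 15 | 6-bromo-2,3,4-trimethoxybenzaldehyde | COc1cc(Br)c(C=O)c(OC)c1OC
F12 | step 14 | 4-bromo-2,6-dimethoxyphenol (bought) | COc1cc(Br)cc(OC)c1O
F13 | step 14 | 2-(benzyloxy)-5-bromo-1,3-dimethoxybenzene | COc1cc(Br)cc(OC)c1OCc1ccccc1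
F14 | step 14 | tetramer benzyl ether A–D (O-benzyl ether of 26) | COc1cc(OC)c(Oc2cc(OC)c(OC)c(Oc3cc(OC)c(OC)c(OC)c3Oc3cc(OC)c(OCc4ccccc4)c(OC)c3)c2)c(OC)c1
F15 | step 23 | henicosaacetate of the target | CC(=O)Oc1cc(OC(C)=O)c(Oc2cc(OC(C)=O)c(OC(C)=O)c(Oc3cc(OC(C)=O)c(OC(C)=O)c(OC(C)=O)c3Oc3cc(OC(C)=O)c(Oc4cc(OC(C)=O)c(OC(C)=O)c(OC(C)=O)c4Oc4cc(OC(C)=O)c(Oc5cc(OC(C)=O)c(OC(C)=O)c(OC(C)=O)c5Oc5cc(OC(C)=O)c(OC(C)=O)c(OC(C)=O)c5)c(OC(C)=O)c4)c(OC(C)=O)c3)c2)c(OC(C)=O)c1
A1 | alternative 1 | octamer hexadecamethyl ether pentaaldehyde (formyl at C4 of rings B, C, E, G and H) | COc1cc(OC)c(Oc2cc(OC)c(C=O)c(Oc3cc(OC)c(C=O)c(OC)c3Oc3cc(OC)c(Oc4cc(OC)c(C=O)c(OC)c4Oc4cc(OC)c(Oc5cc(OC)c(C=O)c(OC)c5Oc5cc(OC)c(C=O)c(OC)c5)c(OC)c4)c(OC)c3)c2)c(OC)c1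
A2 | alternative 1 | octamer hexadecamethyl ether with five free C4 hydroxyls (rings B, C, E, G and H) | COc1cc(OC)c(Oc2cc(OC)c(O)c(Oc3cc(OC)c(O)c(OC)c3Oc3cc(OC)c(Oc4cc(OC)c(O)c(OC)c4Oc4cc(OC)c(Oc5cc(OC)c(O)c(OC)c5Oc5cc(OC)c(O)c(OC)c5)c(OC)c4)c(OC)c3)c2)c(OC)c1
A3 | alternative 2 | 4-methoxy-3-aryloxycyclobut-2-en-1-one carrying the permethylated rings C to H (racemic) | COC1C(=O)C=C1Oc1cc(OC)c(OC)c(OC)c1Oc1cc(OC)c(Oc2cc(OC)c(OC)c(OC)c2Oc2cc(OC)c(Oc3cc(OC)c(OC)c(OC)c3Oc3cc(OC)c(OC)c(OC)c3)c(OC)c2)c(OC)c1
A4 | alternative 2 | 2-(ethynyloxy)-1,3,5-trimethoxybenzene | C#COc1c(OC)cc(OC)cc1OC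
A5 | alternative 2 | octamer eicosamethyl ether with the C3 hydroxyl of ring B free | COc1cc(OC)c(Oc2cc(O)c(OC)c(Oc3cc(OC)c(OC)c(OC)c3Oc3cc(OC)c(Oc4cc(OC)c(OC)c(OC)c4Oc4cc(OC)c(Oc5cc(OC)c(OC)c(OC)c5Oc5cc(OC)c(OC)c(OC)c5)c(OC)c4)c(OC)c3)c2)c(OC)c1
A6 | alternative 3 | bis(diaryl ketone) with carbonyl groups between rings D and E and between rings F and G | COc1cc(OC)c(Oc2cc(OC)c(OC)c(Oc3cc(OC)c(OC)c(OC)c3Oc3cc(OC)c(C(=O)c4cc(OC)c(OC)c(OC)c4Oc4cc(OC)c(C(=O)c5cc(OC)c(OC)c(OC)c5Oc5cc(OC)c(OC)c(OC)c5)c(OC)c4)c(OC)c3)c2)c(OC)c1
A7 | alternative 3 | diester with ester groups between rings D and E and between rings F and G | COc1cc(OC)c(Oc2cc(OC)c(OC)c(Oc3cc(OC)c(OC)c(OC)c3Oc3cc(OC)c(OC(=O)c4cc(OC)c(OC)c(OC)c4Oc4cc(OC)c(OC(=O)c5cc(OC)c(OC)c(OC)c5Oc5cc(OC)c(OC)c(OC)c5)c(OC)c4)c(OC)c3)c2)c(OC)c1
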